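**Plan**
1. Cuts, last to first: six O–benzyl bonds and the lower acetonide; upper C4–C4a (upper ring C); upper C2–O1 (aryl ether); upper C3–C4 (as the C=C of a chalcone); the interflavanyl bond lower C6–upper C4 (as Ar–CHO); lower C2–ring B and lower ring C (chromone).
2. Enabling feature: upper C4 is benzylic to lower ring A, whose O1 (para) and 7-oxygen (ortho) stabilise positive charge there. Its second aryl neighbour, upper C4a, lies ortho to upper O1 and para to the upper 7-oxygen, and the 3-hydroxyl is trans on C3. Ring C therefore maps onto opening of a trans-epoxide by an oxygen-tethered arene.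
3. Forward order: lower ring C (chromone from gallacetophenone), ring B added at lower C2, lower 3,4-diol, formyl carbon on lower C6, chalcone, allylic alcohol, epoxy alcohol, aryl ether carrying upper ring A, upper ring C closed last.
4. Stereochemistry: lower C2 from Rh-catalysed asymmetric 1,4-addition; lower C3/C4 from OsO4 anti to the 2-aryl group; upper C2 from CBS reduction then Mitsunobu inversion; upper C3 from Shi epoxidation; upper C4 from inverting epoxide opening.
5. Target read as: upper unit (2R,3R), 2,3-cis-3,4-trans; lower unit (2S,3R,4R), 2,3-trans-3,4-cis.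

Key step: step 16

Assumption: in the CBS reduction the aryl group is taken as the larger carbonyl substituent (as in acetophenone), and the Rh-catalysed addition is taken to follow the sense known for cyclohexenone ((S)-bisphosphine gives the (S)-adduct); if either sense is opposite, the antipodal catalyst is used.

Abbreviation: Fl = (2S,3R,4R)-7,8-bis(benzyloxy)-2-[4-(benzyloxy)phenyl]-3,4-(isopropylidenedioxy)chroman-6-yl (descriptors of the parent diol 10; 2,3-trans-3,4-cis). Compounds 1, 6, 14 and 18 are commercial.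

**Step 1**
Reactants: 1 gallacetophenone
Product: 2 1-[3,4-bis(benzyloxy)-2-hydroxyphenyl]ethanone
Conditions: BnBr (2.1 equiv), K2CO3 (2.2 equiv), acetone, reflux
Reagents that add atoms: benzyl bromide, BrCc1ccccc1
Why: Williamson etherification; the 2-hydroxyl is hydrogen-bonded to the ketone and should stay free when only two equivalents of benzyl bromide are used.

**Step 2**
Reactants: 2 1-[3,4-bis(benzyloxy)-2-hydroxyphenyl]ethanone
Product: 3 1-[3,4-bis(benzyloxy)-5-bromo-2-hydroxyphenyl]ethanone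
Conditions: NBS (1.05 equiv), MeCN, 0 °C to rt
Reagents that add atoms: N-bromosuccinimide, O=C1CCC(=O)N1Br
Why: Electrophilic aromatic bromination should go to C5, the only free position para to the free phenol and ortho to a benzyloxy group, and places the handle for the later formyl carbon.

**Step 3**
Reactants: 3 1-[3,4-bis(benzyloxy)-5-bromo-2-hydroxyphenyl]ethanone
Product: 5 7,8-bis(benzyloxy)-6-bromo-4H-chromen-4-one, via enaminone 4 (not isolated)
Conditions: Me2NCH(OMe)2, toluene, 100 °C; then conc. HCl, CH2Cl2, 40 °C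
Reagents that add atoms: N,N-dimethylformamide dimethyl acetal, COC(OC)N(C)C
Why: Condensation of the acetyl group with the amide acetal gives the enaminone, and acid-mediated conjugate addition of the phenol with loss of dimethylamine closes lower ring C (standard enaminone chromone synthesis).

**Step 4**
Reactants: 5 7,8-bis(benzyloxy)-6-bromo-4H-chromen-4-one; 6 [4-(benzyloxy)phenyl]boronic acid
Product: 7 (2R)-7,8-bis(benzyloxy)-2-[4-(benzyloxy)phenyl]-6-bromochroman-4-one
Conditions: [Rh(OH)(cod)]2 (2.5 mol %), (R)-2,2'-bis[bis(3,4,5-trifluorophenyl)phosphino]-6,6'-dimethoxy-1,1'-biphenyl (6 mol %), CH2Cl2/H2O, rt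
Reagents that add atoms: none
Why: Rhodium-catalysed asymmetric 1,4-addition of an arylboronic acid to a chromone (Hayashi–Miyaura type), established with electron-poor biaryl bisphosphines, should set lower C2 under catalyst control (R ligand for the 2R flavanone) without base-induced ring opening and without touching the aryl bromide.

**Step 5**
Reactants: 7 (2R)-7,8-bis(benzyloxy)-2-[4-(benzyloxy)phenyl]-6-bromochroman-4-one
Product: 8 (2R,4R)-7,8-bis(benzyloxy)-2-[4-(benzyloxy)phenyl]-6-bromochroman-4-ol (2,4-cis)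
Conditions: NaBH4, THF/MeOH, 0 °C
Reagents that add atoms: none
Why: Hydride reduction of the flavanone with axial delivery should give the 2,4-cis alcohol; the C4 configuration is irrelevant because it is removed in step 6.

**Step 6**
Reactants: 8 (2R,4R)-7,8-bis(benzyloxy)-2-[4-(benzyloxy)phenyl]-6-bromochroman-4-ol
Product: 9 (2R)-7,8-bis(benzyloxy)-2-[4-(benzyloxy)phenyl]-6-bromo-2H-chromene
Conditions: Burgess reagent (MeO2CN(–)SO2N(+)Et3), toluene, 60 °C
Reagents that add atoms: none
Why: Burgess dehydration (syn elimination of the sulfamate, helped by the electron-rich benzylic position) should give the only possible alkene under non-acidic conditions that do not ionise the C2–O bond, so C2 is kept.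

**Step 7**
Reactants: 9 (2R)-7,8-bis(benzyloxy)-2-[4-(benzyloxy)phenyl]-6-bromo-2H-chromene
Product: 10 (2S,3R,4R)-7,8-bis(benzyloxy)-2-[4-(benzyloxy)phenyl]-6-bromochromane-3,4-diol (2,3-trans-3,4-cis)
Conditions: OsO4 (2 mol %), NMO (1.5 equiv), acetone/H2O, rt
Reagents that add atoms: osmium tetroxide (catalytic oxygen carrier), O=[Os](=O)(=O)=O; N-methylmorpholine N-oxide, C[N+]1([O-])CCOCC1; water, O
Why: Catalytic syn-dihydroxylation adds both hydroxyls to C3=C4 from the face opposite the C2 aryl group, the established outcome for flav-3-enes, so lower C3 and C4 are set by the C2 stereocentre.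

**Step 8**
Reactants: 10 (2S,3R,4R)-7,8-bis(benzyloxy)-2-[4-(benzyloxy)phenyl]-6-bromochromane-3,4-diol
Product: 11 Fl–Br, the 3,4-O-isopropylidene derivative (acetonide) of 10
Conditions: Me2C(OMe)2, PPTS (cat.), acetone, rt
Reagents that add atoms: 2,2-dimethoxypropane, COC(C)(C)OC
Why: Acid-catalysed transketalisation closes the cis-fused dioxolane on the cis-diol under conditions mild enough for the benzylic C4–O bond.

**Step 9**
Reactants: 11 Fl–Br
Product: 13 Fl–CHO (lower 6-carbaldehyde), via aryllithium 12 (not isolated)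
Conditions: n-BuLi (1.1 equiv), THF, –78 °C; DMF, –78 to 0 °C; then H2O
Reagents that add atoms: N,N-dimethylformamide, CN(C)C=O
Why: Bromine–lithium exchange followed by formylation of the aryllithium with DMF (Bouveault-type) places the future upper C4 on lower C6; acetonide and benzyl ethers are inert at –78 °C.

**Step 10**
Reactants: 13 Fl–CHO; 14 1-[4-(benzyloxy)phenyl]ethanone
Product: 15 (E)-1-[4-(benzyloxy)phenyl]-3-Fl-prop-2-en-1-one
Conditions: KOH, EtOH/THF, rt
Reagents that add atoms: none
Why: Claisen–Schmidt condensation of a non-enolisable aryl aldehyde with an aryl methyl ketone gives the (E)-chalcone and forms the upper C3–C4 bond; all protecting groups are base-stable.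

**Step 11**
Reactants: 15 (E)-1-[4-(benzyloxy)phenyl]-3-Fl-prop-2-en-1-one
Product: 16 (R,E)-1-[4-(benzyloxy)phenyl]-3-Fl-prop-2-en-1-ol
Conditions: (S)-2-methyl-CBS-oxazaborolidine (20 mol %), BH3·SMe2, THF, –20 °C; then MeOH
Reagents that add atoms: none
Why: Corey–Bakshi–Shibata reduction gives 1,2-reduction of the enone, and with the aryl group as the larger substituent the (S)-catalyst is expected to deliver the (R)-carbinol.

**Step 12**
Reactants: 16 (R,E)-1-[4-(benzyloxy)phenyl]-3-Fl-prop-2-en-1-ol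
Product: 17 (S)-[4-(benzyloxy)phenyl][(2S,3S)-3-Fl-oxiran-2-yl]methanol
Conditions: L-fructose-derived Shi ketone (30 mol %), KHSO5 (as 2KHSO5·KHSO4·K2SO4), K2CO3, Bu4NHSO4, MeCN/CH2(OMe)2, aq. Na2B4O7/Na2EDTA (pH 10.5), 0 °C
Reagents that add atoms: potassium peroxymonosulfate, [K+].[O-]S(=O)(=O)OO
Why: Shi epoxidation of the electron-rich trans-alkene in a basic buffer that spares the acid-labile aryl epoxide; the D-fructose-derived ketone gives (R,R)-epoxides from trans-β-substituted styrenes, so its enantiomer (made from L-sorbose) should set the (2S,3S)-epoxide under reagent control.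

**Step 13**
Reactants: 18 2,3-dihydroxybenzaldehyde
Product: 19 2,3-bis(benzyloxy)benzaldehyde
Conditions: BnBr (2.2 equiv), K2CO3, DMF, rt
Reagents that add atoms: benzyl bromide, BrCc1ccccc1
Why: Williamson etherification of both phenols.

**Step 14**
Reactants: 19 2,3-bis(benzyloxy)benzaldehyde
Product: 21 2,3-bis(benzyloxy)phenol, via aryl formate 20 (not isolated)
Conditions: mCPBA, CH2Cl2, rt; then K2CO3 (cat.), MeOH, rt
Reagents that add atoms: 3-chloroperoxybenzoic acid, OOC(=O)c1cccc(Cl)c1
Why: Dakin-type Baeyer–Villiger oxidation: the electron-rich aryl group migrates to give the aryl formate, which is cleaved by methanolysis.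

**Step 15**
Reactants: 17 (S)-[4-(benzyloxy)phenyl][(2S,3S)-3-Fl-oxiran-2-yl]methanol; 21 2,3-bis(benzyloxy)phenol
Product: 22 1,2-bis(benzyloxy)-3-{(R)-[4-(benzyloxy)phenyl][(2R,3S)-3-Fl-oxiran-2-yl]methoxy}benzene
Conditions: PPh3, DIAD, toluene, 0 °C to rt
Reagents that add atoms: none
Why: Mitsunobu etherification displaces the oxyphosphonium group by the phenol with inversion at C1, turning the (1S)-alcohol into the (1R)-aryl ether; the adjacent epoxide oxygen and the non-polar solvent disfavour ionisation of the 4-benzyloxybenzylic centre.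

**Step 16**
Reactants: 22 1,2-bis(benzyloxy)-3-{(R)-[4-(benzyloxy)phenyl][(2R,3S)-3-Fl-oxiran-2-yl]methoxy}benzene
Product: 23 (2R,3R)-7,8-bis(benzyloxy)-2-[4-(benzyloxy)phenyl]-4-Fl-chroman-3-ol, 2,3-cis-3,4-trans (Fl on the face opposite to the 3-OH and the 2-aryl group)
Conditions: FeBr3 (10 mol %), AgOSO2CF3 (30 mol %), CH2Cl2, –40 to 0 °C; Et3N quench
Reagents that add atoms: none
Why: The iron triflate formed in the flask binds the epoxide oxygen, the C4–O bond (benzylic to lower ring A and supported by its para ring oxygen and ortho benzyloxy group) stretches, and C6 of the 2,3-bis(benzyloxy)phenyl ether (the future C4a, ortho to the ether oxygen and para to a benzyloxy group) attacks C4 anti to the leaving oxygen, followed by rearomatisation. The closest known reaction is the Lewis-acid-catalysed intramolecular Friedel–Crafts epoxy-arene cyclisation of aryl 3-arylglycidyl ethers to trans-4-arylchroman-3-ols. Upper ring C closes in the 6-endo mode, preferred over 5-exo attack at C3 because only C4 is benzylic. The one new stereocentre, upper C4, is fixed by the configuration of the trans-epoxide through inversion, which puts the lower flavanyl group trans to the 3-hydroxyl, while C2 and C3 pass through unchanged. The step needs site selectivity among the arenes and chemoselectivity over the lower acetonide and the C2 aryl ether: only the ether ring offers an activated carbon that reaches C4 through a six-membered transition state, and the strained epoxide should ionise at low temperature before the lower C4–O acetal bond or the C2–O bond does.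

**Step 17**
Reactants: 23 (2R,3R)-7,8-bis(benzyloxy)-2-[4-(benzyloxy)phenyl]-4-Fl-chroman-3-ol
Product: 24 hexa-O-benzyl triol: 23 with the lower 3,4-acetonide replaced by the free (3R,4R)-cis-diol
Conditions: AcOH/H2O/THF, 40 °C
Reagents that add atoms: none
Why: Acid-catalysed acetal hydrolysis cleaves at the ketal carbon under conditions too mild to ionise the benzylic lower C4–O bond or the interflavanyl bond, and benzyl ethers are stable.

**Step 18**
Reactants: 24 hexa-O-benzyl triol
Product: 25 target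
Conditions: H2 (1 atm), Pd(OH)2/C, THF/MeOH, rt
Reagents that add atoms: none
Why: Catalytic hydrogenolysis removes the six aryl benzyl ethers, which cleave faster than the benzylic C4–OH, C2–O1 and C4–aryl bonds, so the reaction is stopped once six equivalents of hydrogen are taken up.

**Compound list**
1 | gallacetophenone | CC(=O)c1ccc(O)c(O)c1O | starting material
2 | 1-[3,4-bis(benzyloxy)-2-hydroxyphenyl]ethanone | CC(=O)c1ccc(OCc2ccccc2)c(OCc2ccccc2)c1O | intermediate
3 | 1-[3,4-bis(benzyloxy)-5-bromo-2-hydroxyphenyl]ethanone | CC(=O)c1cc(Br)c(OCc2ccccc2)c(OCc2ccccc2)c1O | intermediate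
4 | (E)-1-[3,4-bis(benzyloxy)-5-bromo-2-hydroxyphenyl]-3-(dimethylamino)prop-2-en-1-one | CN(C)/C=C/C(=O)c1cc(Br)c(OCc2ccccc2)c(OCc2ccccc2)c1O | intermediate (not isolated)
5 | 7,8-bis(benzyloxy)-6-bromo-4H-chromen-4-one | O=c1ccoc2c(OCc3ccccc3)c(OCc3ccccc3)c(Br)cc12 | intermediate
6 | [4-(benzyloxy)phenyl]boronic acid | OB(O)c1ccc(OCc2ccccc2)cc1 | starting material
7 | (2R)-7,8-bis(benzyloxy)-2-[4-(benzyloxy)phenyl]-6-bromochroman-4-one | O=C1C[C@H](c2ccc(OCc3ccccc3)cc2)Oc2c(OCc3ccccc3)c(OCc3ccccc3)c(Br)cc12 | intermediate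
8 | (2R,4R)-7,8-bis(benzyloxy)-2-[4-(benzyloxy)phenyl]-6-bromochroman-4-ol | O[C@@H]1C[C@H](c2ccc(OCc3ccccc3)cc2)Oc2c(OCc3ccccc3)c(OCc3ccccc3)c(Br)cc12 | intermediate
9 | (2R)-7,8-bis(benzyloxy)-2-[4-(benzyloxy)phenyl]-6-bromo-2H-chromene | Brc1cc2C=C[C@H](c3ccc(OCc4ccccc4)cc3)Oc2c(OCc3ccccc3)c1OCc1ccccc1 | intermediate
10 | (2S,3R,4R)-7,8-bis(benzyloxy)-2-[4-(benzyloxy)phenyl]-6-bromochromane-3,4-diol | Brc1cc2[C@@H](O)[C@@H](O)[C@H](c3ccc(OCc4ccccc4)cc3)Oc2c(OCc3ccccc3)c1OCc1ccccc1 | intermediate
11 | Fl–Br, 3,4-acetonide of 10 | Brc1cc2[C@H]3OC(C)(C)O[C@H]3[C@H](c3ccc(OCc4ccccc4)cc3)Oc2c(OCc3ccccc3)c1OCc1ccccc1 | intermediate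
12 | Fl–Li, 6-lithio derivative of the lower acetonide | [Li]c1cc2[C@H]3OC(C)(C)O[C@H]3[C@H](c3ccc(OCc4ccccc4)cc3)Oc2c(OCc3ccccc3)c1OCc1ccccc1 | intermediate (not isolated)
13 | Fl–CHO, 3,4-acetonide of (2S,3R,4R)-7,8-bis(benzyloxy)-2-[4-(benzyloxy)phenyl]-3,4-dihydroxychromane-6-carbaldehyde | O=Cc1cc2[C@H]3OC(C)(C)O[C@H]3[C@H](c3ccc(OCc4ccccc4)cc3)Oc2c(OCc3ccccc3)c1OCc1ccccc1 | intermediate
14 | 1-[4-(benzyloxy)phenyl]ethanone | CC(=O)c1ccc(OCc2ccccc2)cc1 | starting material
15 | (E)-1-[4-(benzyloxy)phenyl]-3-Fl-prop-2-en-1-one | O=C(/C=C/c1cc2[C@H]3OC(C)(C)O[C@H]3[C@H](c3ccc(OCc4ccccc4)cc3)Oc2c(OCc3ccccc3)c1OCc1ccccc1)c1ccc(OCc2ccccc2)cc1 | intermediate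
16 | (R,E)-1-[4-(benzyloxy)phenyl]-3-Fl-prop-2-en-1-ol | O[C@H](/C=C/c1cc2[C@H]3OC(C)(C)O[C@H]3[C@H](c3ccc(OCc4ccccc4)cc3)Oc2c(OCc3ccccc3)c1OCc1ccccc1)c1ccc(OCc2ccccc2)cc1 | intermediate
17 | (S)-[4-(benzyloxy)phenyl][(2S,3S)-3-Fl-oxiran-2-yl]methanol | O[C@H]([C@@H]1O[C@H]1c1cc2[C@H]3OC(C)(C)O[C@H]3[C@H](c3ccc(OCc4ccccc4)cc3)Oc2c(OCc3ccccc3)c1OCc1ccccc1)c1ccc(OCc2ccccc2)cc1 | intermediate
18 | 2,3-dihydroxybenzaldehyde | O=Cc1cccc(O)c1O | starting material
19 | 2,3-bis(benzyloxy)benzaldehyde | O=Cc1cccc(OCc2ccccc2)c1OCc1ccccc1 | intermediate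
20 | 2,3-bis(benzyloxy)phenyl formate | O=COc1cccc(OCc2ccccc2)c1OCc1ccccc1 | intermediate (not isolated)
21 | 2,3-bis(benzyloxy)phenol | Oc1cccc(OCc2ccccc2)c1OCc1ccccc1 | intermediate
22 | 1,2-bis(benzyloxy)-3-{(R)-[4-(benzyloxy)phenyl][(2R,3S)-3-Fl-oxiran-2-yl]methoxy}benzene | c1ccccc1COc1ccc(cc1)[C@@H](Oc1cccc(OCc2ccccc2)c1OCc1ccccc1)[C@@H]1O[C@H]1c1cc2[C@H]3OC(C)(C)O[C@H]3[C@H](c3ccc(OCc4ccccc4)cc3)Oc2c(OCc3ccccc3)c1OCc1ccccc1 | intermediate
23 | (2R,3R)-7,8-bis(benzyloxy)-2-[4-(benzyloxy)phenyl]-4-Fl-chroman-3-ol, 2,3-cis-3,4-trans | c1ccccc1COc1ccc(cc1)[C@H]1Oc2c(ccc(OCc3ccccc3)c2OCc2ccccc2)[C@H](c2cc3[C@H]4OC(C)(C)O[C@H]4[C@H](c4ccc(OCc5ccccc5)cc4)Oc3c(OCc3ccccc3)c2OCc2ccccc2)[C@H]1O | intermediate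
24 | hexa-O-benzyl triol (23 with free lower (3R,4R)-cis-3,4-diol) | c1ccccc1COc1ccc(cc1)[C@H]1Oc2c(ccc(OCc3ccccc3)c2OCc2ccccc2)[C@H](c2cc3[C@@H](O)[C@@H](O)[C@H](c4ccc(OCc5ccccc5)cc4)Oc3c(OCc3ccccc3)c2OCc2ccccc2)[C@H]1O | intermediate
25 | CNP0391561.9 | Oc1ccc([C@H]2Oc3c(ccc(O)c3O)[C@H](c3cc4c(c(O)c3O)O[C@@H](c3ccc(O)cc3)[C@H](O)[C@@H]4O)[C@H]2O)cc1 | target

**Step count and risks**
Total: 18 steps. Longest linear sequence: 16 steps (steps 1–12 and 15–18).

Steps most likely to fail:

Step 16. The activated epoxide may ionise fully, so that a 1,2-hydride shift to the benzyl ketone (Meinwald rearrangement), stereorandom ring closure or cleavage of the lower acetal competes with the Friedel–Crafts closure. The fallback sets out from 22: the epoxide is opened at the benzylic carbon with inversion by sodium benzenethiolate (PhSNa, THF/MeOH, 0 °C) to give the anti β-hydroxy sulfide F1. The sulfide is then activated with a thiophilic silver salt (AgBF4, 2,6-di-tert-butylpyridine, CH2Cl2, –40 °C), the way flavan C4 cations are generated from 4-thioethers. The tethered arene should close ring C trans to the 3-hydroxyl, which brings the route back at 23. This separates cation generation from an oxophilic Lewis acid.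

Step 15. The oxyphosphonium intermediate may ionise at the 4-benzyloxybenzylic carbon, eroding the configuration at C1, or substitution at the hindered carbinol may be slow. The fallback makes the aryl–oxygen bond instead of the alkyl–oxygen bond, so that nothing is substituted at the stereocentre. It sets out from 15: reduction with the (R)-oxazaborolidine gives the epimeric (S)-allylic alcohol F2. Commercial 3-bromocatechol is benzylated (BnBr, K2CO3, DMF) to 1,2-bis(benzyloxy)-3-bromobenzene F3. Palladium-catalysed C–O cross-coupling of F2 with F3 ([Pd(allyl)Cl]2, the di-tert-butyl biaryl phosphine RockPhos, Cs2CO3, toluene, 80 °C) gives the (S)-allyl aryl ether F4 with retention. Shi epoxidation of F4 with the same L-fructose-derived ketone then returns the route at 22.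

Step 12. Facial selectivity may be poor next to the free carbinol (a mismatched pairing), the dioxirane may oxidise the benzylic alcohol, or the very electron-rich aryl epoxide may open during isolation. The fallback sets the epoxide at the enone stage and the carbinol afterwards. It sets out from 15: Juliá–Colonna epoxidation (poly-L-leucine, urea–H2O2, DBU, THF) gives the (2R,3S)-epoxy ketone F5, whose carbonyl group stabilises the epoxide. Chelation-controlled reduction with Zn(BH4)2 (Et2O, –20 °C), which gives anti epoxy alcohols from trans-α,β-epoxy ketones, then returns the route at 17.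

**Further compounds**
F1 | step 16 | (1R,2S,3R)-3-[2,3-bis(benzyloxy)phenoxy]-3-[4-(benzyloxy)phenyl]-1-Fl-1-(phenylsulfanyl)propan-2-ol (anti β-hydroxy sulfide from 22) | c1ccccc1COc1ccc(cc1)[C@@H](Oc1cccc(OCc2ccccc2)c1OCc1ccccc1)[C@H](O)[C@H](Sc1ccccc1)c1cc2[C@H]3OC(C)(C)O[C@H]3[C@H](c3ccc(OCc4ccccc4)cc3)Oc2c(OCc3ccccc3)c1OCc1ccccc1
F2 | step 15 | (S,E)-1-[4-(benzyloxy)phenyl]-3-Fl-prop-2-en-1-ol | O[C@@H](/C=C/c1cc2[C@H]3OC(C)(C)O[C@H]3[C@H](c3ccc(OCc4ccccc4)cc3)Oc2c(OCc3ccccc3)c1OCc1ccccc1)c1ccc(OCc2ccccc2)cc1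
F3 | step 15 | 1,2-bis(benzyloxy)-3-bromobenzene | Brc1cccc(OCc2ccccc2)c1OCc1ccccc1
F4 | step 15 | 1,2-bis(benzyloxy)-3-{[(S,E)-1-[4-(benzyloxy)phenyl]-3-Fl-prop-2-en-1-yl]oxy}benzene | c1ccccc1COc1ccc(cc1)[C@@H](Oc1cccc(OCc2ccccc2)c1OCc1ccccc1)/C=C/c1cc2[C@H]3OC(C)(C)O[C@H]3[C@H](c3ccc(OCc4ccccc4)cc3)Oc2c(OCc3ccccc3)c1OCc1ccccc1
F5 | step 12 | [4-(benzyloxy)phenyl][(2R,3S)-3-Fl-oxiran-2-yl]methanone | O=C([C@@H]1O[C@H]1c1cc2[C@H]3OC(C)(C)O[C@H]3[C@H](c3ccc(OCc4ccccc4)cc3)Oc2c(OCc3ccccc3)c1OCc1ccccc1)c1ccc(OCc2ccccc2)cc1
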